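**Plan**

Locants used in the text are elemane-type (systematic names carry their own): ring C5–C10; C10 bears methyl and vinyl, C9 is CH2, C8 the acyloxy carbon, C7 bears C11 (acrylic acid), C6 the hydroxyl, C5 bears C4 (hydroxy-isopropenyl carbon).
Retrosynthesis: cut the C8 ester bond first (side-chain acid), trace C4 back to a lactone carbonyl bonded to the C8 oxygen and C11–C7 to an alkenyl bromide, then cut the ring bonds C8–C9 and C5–C10 together, which leaves a 2-pyrone and isoprene.
Enabling feature: the C8 oxygen and C4 are cis-1,4 across the cyclohexane, so O8–C4(=O) is a bridging δ-lactone; ring plus lactone form a 2-oxabicyclo[2.2.2]oct-5-en-3-one, the direct [4+2] adduct of a 2-pyrone, and the methyl/vinyl pair on C10 is the 1,2-double bond of isoprene.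
Forward: the cycloaddition builds the carbocycle as the bridged lactone; the bridgehead ester is excised; C11–C12 is coupled to C7; an ene reaction oxygenates C6; two hydride deliveries set C6 and C7; lactone opening frees O8 and turns C4 into a masked hydroxy-isopropenyl group; acylation and unmasking follow.
Stereochemistry: C5, C8 and C10 come from the cycloaddition (lactone bridge cis, vinyl endo, absolute sense from the chiral copper catalyst); C6 and C7 from attack on the lactone face of the rigid bicycle; the side-chain centre from the chiral pool.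

Key step: step 1

Assumption: the (S,S) ligand is taken, from a square-planar chelate model, to leave open the pyrone face that leads to the enantiomer drawn; if the sense proved opposite, the (R,R) ligand would be used and nothing else changes.

**Route**

Step 1
Reactants: 1 methyl 5-bromo-2-oxo-2H-pyran-3-carboxylate; 2 isoprene
Product: 3 methyl 6-bromo-8-methyl-3-oxo-8-vinyl-2-oxabicyclo[2.2.2]oct-5-ene-4-carboxylate (vinyl endo)
Conditions: Cu(OTf)2 (10 mol%), (S,S)-2,2'-isopropylidenebis(4-tert-butyl-2-oxazoline) (12 mol%), 4 Å MS, CH2Cl2, −30 → 0 °C, 2 (5 equiv)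
Reagents that add atoms: none
Why: Proposed new method: Cu(OTf)2 carrying the bis(oxazoline) chelates the ester and lactone carbonyls of 1 and lowers its LUMO, so the methyl-substituted double bond of 2 should add as the 2π partner in an asynchronous inverse-electron-demand [4+2], its CH2 terminus bonding to the electrophilic pyrone C6 (future C8) while positive charge builds at the tertiary allylic carbon (future C10), which then bonds to the malonate-type pyrone C3 (future C5); the closest known reaction type is the copper–bis(oxazoline)-catalysed inverse-demand Diels–Alder reaction of 3-alkoxycarbonyl-2-pyrones with enol ethers and indenes, together with the thermal addition of conjugated alkenes through one double bond to halogenated 2-pyrones. The carbocycle C5–C10 closes by suprafacial [4+2] cycloaddition across the pyrone termini and gives the 2-oxabicyclo[2.2.2]oct-5-en-3-one. C5 and C8 become the bridgeheads of one lactone bridge, so the C8 oxygen and the C5 carbonyl carbon are cis by construction; C10 is set by the endo rule, the vinyl group lying over the diene (secondary overlap) and the methyl group exo on the lactone side; the absolute sense is set by the tert-butyl groups of the ligand, which leave one face of the chelated pyrone open. The step needs periselectivity (pyrone as 4π partner), site selectivity for the 1,1-disubstituted double bond of 2 and C6-first regiochemistry; all three should follow from Markovnikov polarisation of the nucleophilic diene against the chelated electron-poor pyrone, and the low temperature should keep the endo-vinyl adduct from Cope rearrangement to the fused isomer.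

Step 2
Reactants: 3 methyl 6-bromo-8-methyl-3-oxo-8-vinyl-2-oxabicyclo[2.2.2]oct-5-ene-4-carboxylate
Product: 4 6-bromo-8-methyl-3-oxo-8-vinyl-2-oxabicyclo[2.2.2]oct-5-ene-4-carboxylic acid
Conditions: LiI, EtOAc, reflux; then 1 M HCl
Reagents that add atoms: none
Why: Iodide should cleave the methyl ester by SN2 attack at the methyl carbon (Krapcho-type dealkylation), a path closed to the bridgehead C8–O bond of the lactone, and the bridgehead β-carbonyl acid cannot decarboxylate through an enol (Bredt).

Step 3
Reactants: 4 6-bromo-8-methyl-3-oxo-8-vinyl-2-oxabicyclo[2.2.2]oct-5-ene-4-carboxylic acid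
Product: 6 (1S,4S,8R)-6-bromo-8-methyl-8-vinyl-2-oxabicyclo[2.2.2]oct-5-en-3-one, via thiohydroxamate ester 5 (not isolated)
Conditions: N-hydroxypyridine-2-thione, DCC, DMAP (cat.), CH2Cl2, dark, 0 °C → rt; then t-BuSH (excess), hν (tungsten lamp), rt
Reagents that add atoms: none
Why: Barton reductive decarboxylation: the thiohydroxamate ester fragments to CO2 and the C5 bridgehead radical, which takes hydrogen from the thiol; the bicycle fixes the configuration at C5, and the high thiol concentration should outrun 3-exo attack of the radical on the neighbouring vinyl group.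

Step 4
Reactants: 6 (1S,4S,8R)-6-bromo-8-methyl-8-vinyl-2-oxabicyclo[2.2.2]oct-5-en-3-one; 7 (2-tert-butoxy-2-oxoethyl)zinc bromide
Product: 8 tert-butyl 2-[(1S,4S,8R)-8-methyl-3-oxo-8-vinyl-2-oxabicyclo[2.2.2]oct-5-en-6-yl]acetate
Conditions: Pd(dba)2 (5 mol%), P(t-Bu)3 (10 mol%), THF, rt
Reagents that add atoms: none
Why: Negishi-type coupling of a Reformatsky reagent with an alkenyl bromide; the bulky electron-rich phosphine should favour insertion of zerovalent palladium into the C7–Br bond over ionisation of the allylic lactone, and the weakly basic zinc enolate should leave the β,γ-double bond in place.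

Step 5
Reactants: 8 tert-butyl 2-[(1S,4S,8R)-8-methyl-3-oxo-8-vinyl-2-oxabicyclo[2.2.2]oct-5-en-6-yl]acetate
Product: 11 tert-butyl 2-(8-methyl-3,5-dioxo-8-vinyl-2-oxabicyclo[2.2.2]octan-6-ylidene)acetate (ester on the side of bridgehead C1), via allylic hydroperoxide 9 (not isolated), via peroxyacetate 10 (not isolated)
Conditions: O2, tetraphenylporphyrin (cat.), hν (visible), CH2Cl2, 0 °C; then Ac2O, pyridine, DMAP (cat.), 0 °C → rt
Reagents that add atoms: oxygen, O=O
Why: Schenck ene reaction followed by Kornblum–DeLaMare dehydration: singlet oxygen can only bond to C6 and take hydrogen from C11, because the other allylic hydrogens sit on bridgeheads (Bredt), which moves the double bond to C7=C11; acetylation of the hydroperoxide and loss of acetic acid should give the C6 ketone.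

Step 6
Reactants: 11 tert-butyl 2-(8-methyl-3,5-dioxo-8-vinyl-2-oxabicyclo[2.2.2]octan-6-ylidene)acetate
Product: 12 tert-butyl 2-(5-hydroxy-8-methyl-3-oxo-8-vinyl-2-oxabicyclo[2.2.2]octan-6-ylidene)acetate (hydroxyl cis to vinyl)
Conditions: NaBH4, CeCl3·7H2O, MeOH/CH2Cl2, −78 °C
Reagents that add atoms: none
Why: Luche 1,2-reduction: hydride should reach the C6 carbonyl from the lactone-bridge face, because the other face is covered by the endo vinyl group on C10, so the new hydroxyl is cis to the vinyl group and trans to C4 as in the target.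

Step 7
Reactants: 12 tert-butyl 2-(5-hydroxy-8-methyl-3-oxo-8-vinyl-2-oxabicyclo[2.2.2]octan-6-ylidene)acetate
Product: 13 triethylsilyl ether of 12
Conditions: Et3SiOTf, 2,6-lutidine, CH2Cl2, −78 → 0 °C
Reagents that add atoms: triethylsilyl trifluoromethanesulfonate, CC[Si](CC)(CC)OS(=O)(=O)C(F)(F)F
Why: Silylation of a hindered secondary alcohol by a silyl triflate; the ether blocks later lactonisation onto C12 and adds bulk to the vinyl face.

Step 8
Reactants: 13 triethylsilyl ether of 12
Product: 14 tert-butyl 2-[8-methyl-3-oxo-5-(triethylsilyloxy)-8-vinyl-2-oxabicyclo[2.2.2]octan-6-yl]acetate (C5 oxygen and C6 side chain both cis to vinyl)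
Conditions: Cu(OAc)2 (5 mol%), 1,2-bis(diphenylphosphino)benzene (5 mol%), (EtO)2MeSiH, t-BuOH, toluene, 0 °C → rt
Reagents that add atoms: none
Why: Copper hydride conjugate reduction of a β,β-disubstituted enoate: hydride should be delivered to C7 from the lactone-bridge face, away from the C6 silyl ether and the C9–C10 bridge, which places C11 cis to the C6 oxygen; vinyl group, lactone and ester are inert to the ligated monovalent copper hydride.

Step 9
Reactants: 14 tert-butyl 2-[8-methyl-3-oxo-5-(triethylsilyloxy)-8-vinyl-2-oxabicyclo[2.2.2]octan-6-yl]acetate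
Product: 16 hydroxy allylsilane (cyclohexane: C10 methyl/vinyl; C8 OH; C7 CH2CO2t-Bu; C6 OSiEt3; C5 C(=CH2)CH2SiMe3), via bis(silylmethyl) carbinol 15 (not isolated)
Conditions: Me3SiCH2MgCl (5 equiv), CeCl3 (5 equiv), THF, −78 °C → rt; aq NH4Cl; then silica gel, CH2Cl2, rt
Reagents that add atoms: (trimethylsilyl)methylmagnesium chloride, C[Si](C)(C)C[Mg]Cl
Why: Cerium-mediated double addition of the silylmethyl Grignard reagent to the strained bridged lactone, then acid-catalysed Peterson elimination on silica, should open the lactone, free the C8 hydroxyl with the configuration fixed in step 1 and leave C4 as a 2-substituted allylsilane; the hindered tert-butyl ester and the non-basic organocerium reagent should spare C12 and the C5 stereocentre.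

Step 10
Reactants: 16 hydroxy allylsilane
Product: 19 tert-butyl acrylate (as 16 but C7 bears C(=CH2)CO2t-Bu), via Mannich base 17 (not isolated), via ammonium iodide 18 (not isolated)
Conditions: LiN(i-Pr)2 (3.2 equiv), THF, −78 °C; CH2=NMe2+ I− (1.5 equiv), −78 → −20 °C; then MeI, MeOH, rt; then DBU, CH2Cl2, rt
Reagents that add atoms: Eschenmoser's salt, C=[N+](C)C.[I-]
Why: α-Methylenation of an ester: the lithium enolate (formed beside the C8 alkoxide) undergoes a Mannich reaction with the iminium salt, and quaternisation followed by E1cB elimination should give the acrylate; C7 is not acidic and keeps its configuration.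

Step 11
Reactants: 20 methyl (R)-2-(2,2-dimethyl-1,3-dioxolan-4-yl)acetate
Product: 23 methyl (R)-2-(2,2-dimethyl-1,3-dioxolan-4-yl)acrylate, via Mannich base 21 (not isolated), via ammonium iodide 22 (not isolated)
Conditions: LiN(i-Pr)2 (1.1 equiv), THF, −78 °C; CH2=NMe2+ I−, −78 °C; then MeI, MeOH, rt; then DBU, CH2Cl2, rt
Reagents that add atoms: Eschenmoser's salt, C=[N+](C)C.[I-]
Why: The same Mannich–elimination methylenation; the β-alkoxy enolate is kept at −78 °C to avoid β-elimination, and the dioxolane stereocentre from the chiral pool is not touched.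

Step 12
Reactants: 23 methyl (R)-2-(2,2-dimethyl-1,3-dioxolan-4-yl)acrylate
Product: 24 (R)-2-(2,2-dimethyl-1,3-dioxolan-4-yl)acrylic acid
Conditions: LiOH, THF/H2O, 0 °C; then cold 0.5 M HCl to pH 4
Reagents that add atoms: lithium hydroxide, [Li+].[OH-]
Why: Saponification of an unhindered methyl ester; the stereocentre is not acidic and the acetonide tolerates the brief cold acidification.

Step 13
Reactants: 19 tert-butyl acrylate with free C8 hydroxyl; 24 (R)-2-(2,2-dimethyl-1,3-dioxolan-4-yl)acrylic acid
Product: 26 C8 ester of 19 and 24, via mixed anhydride 25 (not isolated)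
Conditions: 24, 2,4,6-trichlorobenzoyl chloride, Et3N, THF, rt; then 19, DMAP, toluene, rt → 40 °C
Reagents that add atoms: none
Why: Yamaguchi esterification through the mixed anhydride and the acylpyridinium ion; the C8 hydroxyl is the only free hydroxyl in 19.

Step 14
Reactants: 26 C8 ester of 19 and 24
Product: 28 tetraol tert-butyl ester (target with C12 as tert-butyl ester), via epoxysilane 27 (not isolated)
Conditions: mCPBA (1.05 equiv), NaHCO3, CH2Cl2, −20 → 0 °C; then AcOH/THF/H2O (3:1:1), rt → 40 °C
Reagents that add atoms: mCPBA, O=C(OO)c1cccc(Cl)c1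
Why: Peracid epoxidation should be selective for the electron-rich 1,1-disubstituted allylsilane double bond over the vinyl group and the two acrylates; aqueous acetic acid then opens the β-silyl epoxide with loss of silicon (acid Peterson-type fragmentation) to the 2-substituted allylic alcohol and hydrolyses the acetonide and the triethylsilyl ether, while the tert-butyl ester resists this weak acid.

Step 15
Reactants: 28 tetraol tert-butyl ester
Product: 30 CNP0348657.7, via pentakis(trimethylsilyl) derivative 29 (not isolated)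
Conditions: Me3SiOTf (10 equiv), 2,6-lutidine (15 equiv), CH2Cl2, 0 °C; then MeOH, aqueous citrate buffer pH 4–5, 0 °C, short contact
Reagents that add atoms: none
Why: Silyl triflate-mediated cleavage of the tert-butyl ester (loss of isobutene from the O-silylated ester) under buffered, non-protic conditions, with the hydroxyls carried as trimethylsilyl ethers that hydrolyse in the brief buffered work-up; this avoids the strong protic acid that would lactonise the C6 hydroxyl onto C12.

**Compound list**

1 | methyl 5-bromo-2-oxo-2H-pyran-3-carboxylate | COC(=O)C1=CC(Br)=COC1=O | starting material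
2 | isoprene (2-methylbuta-1,3-diene) | C=CC(C)=C | starting material
3 | methyl 6-bromo-8-methyl-3-oxo-8-vinyl-2-oxabicyclo[2.2.2]oct-5-ene-4-carboxylate; vinyl over the C5=C6 bridge (endo), methyl towards the lactone bridge | C=C[C@@]1(C)C[C@@H]2OC(=O)[C@@]1(C(=O)OC)C=C2Br | intermediate
4 | 6-bromo-8-methyl-3-oxo-8-vinyl-2-oxabicyclo[2.2.2]oct-5-ene-4-carboxylic acid, configured as 3 | C=C[C@@]1(C)C[C@@H]2OC(=O)[C@@]1(C(=O)O)C=C2Br | intermediate
5 | 2-thioxopyridin-1(2H)-yl ester of 4 | C=C[C@@]1(C)C[C@@H]2OC(=O)[C@@]1(C(=O)ON3C=CC=CC3=S)C=C2Br | intermediate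
6 | (1S,4S,8R)-6-bromo-8-methyl-8-vinyl-2-oxabicyclo[2.2.2]oct-5-en-3-one | C=C[C@@]1(C)C[C@@H]2OC(=O)[C@H]1C=C2Br | intermediate
7 | (2-tert-butoxy-2-oxoethyl)zinc bromide | CC(C)(C)OC(=O)C[Zn]Br | starting material
8 | tert-butyl 2-[(1S,4S,8R)-8-methyl-3-oxo-8-vinyl-2-oxabicyclo[2.2.2]oct-5-en-6-yl]acetate | C=C[C@@]1(C)C[C@@H]2OC(=O)[C@H]1C=C2CC(=O)OC(C)(C)C | intermediate
9 | tert-butyl 2-(5-hydroperoxy-8-methyl-3-oxo-8-vinyl-2-oxabicyclo[2.2.2]octan-6-ylidene)acetate; hydroperoxide on the lactone face, ester on the side of bridgehead C1 | C=C[C@@]1(C)C[C@@H]2OC(=O)[C@H]1[C@@H](OO)/C2=C/C(=O)OC(C)(C)C | intermediate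
10 | peroxyacetate of 9 | C=C[C@@]1(C)C[C@@H]2OC(=O)[C@H]1[C@@H](OOC(C)=O)/C2=C/C(=O)OC(C)(C)C | intermediate
11 | tert-butyl 2-(8-methyl-3,5-dioxo-8-vinyl-2-oxabicyclo[2.2.2]octan-6-ylidene)acetate; ester on the side of bridgehead C1 | C=C[C@@]1(C)C[C@@H]2OC(=O)[C@H]1C(=O)/C2=C/C(=O)OC(C)(C)C | intermediate
12 | tert-butyl 2-(5-hydroxy-8-methyl-3-oxo-8-vinyl-2-oxabicyclo[2.2.2]octan-6-ylidene)acetate; hydroxyl on the face of the C7–C8 bridge, cis to vinyl | C=C[C@@]1(C)C[C@@H]2OC(=O)[C@H]1[C@H](O)/C2=C/C(=O)OC(C)(C)C | intermediate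
13 | triethylsilyl ether of 12 | C=C[C@@]1(C)C[C@@H]2OC(=O)[C@H]1[C@H](O[Si](CC)(CC)CC)/C2=C/C(=O)OC(C)(C)C | intermediate
14 | tert-butyl 2-[8-methyl-3-oxo-5-(triethylsilyloxy)-8-vinyl-2-oxabicyclo[2.2.2]octan-6-yl]acetate; C5 oxygen and C6 side chain both on the face of the C7–C8 bridge | C=C[C@@]1(C)C[C@@H]2OC(=O)[C@H]1[C@H](O[Si](CC)(CC)CC)[C@@H]2CC(=O)OC(C)(C)C | intermediate
15 | monocyclic diol: as 16 but C5 bears C(OH)(CH2SiMe3)2 | C=C[C@@]1(C)C[C@H](O)[C@@H](CC(=O)OC(C)(C)C)[C@@H](O[Si](CC)(CC)CC)[C@@H]1C(O)(C[Si](C)(C)C)C[Si](C)(C)C | intermediate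
16 | hydroxy allylsilane: cyclohexane with C10 methyl/vinyl, C8 OH, C7 CH2CO2t-Bu, C6 OSiEt3, C5 C(=CH2)CH2SiMe3; spatial arrangement of the ring centres as in the target | C=C[C@@]1(C)C[C@H](O)[C@@H](CC(=O)OC(C)(C)C)[C@@H](O[Si](CC)(CC)CC)[C@@H]1C(=C)C[Si](C)(C)C | intermediate
17 | Mannich base: 16 with CH2NMe2 on C11 (epimers at C11) | C=C[C@@]1(C)C[C@H](O)[C@@H](C(CN(C)C)C(=O)OC(C)(C)C)[C@@H](O[Si](CC)(CC)CC)[C@@H]1C(=C)C[Si](C)(C)C | intermediate
18 | trimethylammonium iodide of 17 | C=C[C@@]1(C)C[C@H](O)[C@@H](C(C[N+](C)(C)C)C(=O)OC(C)(C)C)[C@@H](O[Si](CC)(CC)CC)[C@@H]1C(=C)C[Si](C)(C)C.[I-] | intermediate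
19 | tert-butyl acrylate: 16 with C7 bearing C(=CH2)CO2t-Bu | C=C[C@@]1(C)C[C@H](O)[C@@H](C(=C)C(=O)OC(C)(C)C)[C@@H](O[Si](CC)(CC)CC)[C@@H]1C(=C)C[Si](C)(C)C | intermediate
20 | methyl (R)-2-(2,2-dimethyl-1,3-dioxolan-4-yl)acetate | COC(=O)C[C@@H]1COC(C)(C)O1 | starting material
21 | methyl 3-(dimethylamino)-2-[(R)-2,2-dimethyl-1,3-dioxolan-4-yl]propanoate (epimers at C2) | COC(=O)C(CN(C)C)[C@@H]1COC(C)(C)O1 | intermediate
22 | trimethylammonium iodide of 21 | COC(=O)C(C[N+](C)(C)C)[C@@H]1COC(C)(C)O1.[I-] | intermediate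
23 | methyl (R)-2-(2,2-dimethyl-1,3-dioxolan-4-yl)acrylate | COC(=O)C(=C)[C@@H]1COC(C)(C)O1 | intermediate
24 | (R)-2-(2,2-dimethyl-1,3-dioxolan-4-yl)acrylic acid | OC(=O)C(=C)[C@@H]1COC(C)(C)O1 | intermediate
25 | mixed anhydride of 24 and 2,4,6-trichlorobenzoic acid | C=C(C(=O)OC(=O)c1c(Cl)cc(Cl)cc1Cl)[C@@H]1COC(C)(C)O1 | intermediate
26 | 19 acylated at the C8 oxygen by 24 | C=C[C@@]1(C)C[C@H](OC(=O)C(=C)[C@@H]2COC(C)(C)O2)[C@@H](C(=C)C(=O)OC(C)(C)C)[C@@H](O[Si](CC)(CC)CC)[C@@H]1C(=C)C[Si](C)(C)C | intermediate
27 | 26 with the allylsilane double bond epoxidised (epimers at the oxirane carbon) | C=C[C@@]1(C)C[C@H](OC(=O)C(=C)[C@@H]2COC(C)(C)O2)[C@@H](C(=C)C(=O)OC(C)(C)C)[C@@H](O[Si](CC)(CC)CC)[C@@H]1C3(C[Si](C)(C)C)CO3 | intermediate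
28 | tert-butyl ester of the target acid (all four hydroxyls free) | C=C[C@@]1(C)C[C@H](OC(=O)C(=C)[C@@H](O)CO)[C@@H](C(=C)C(=O)OC(C)(C)C)[C@@H](O)[C@@H]1C(=C)CO | intermediate
29 | trimethylsilyl ester tetrakis(trimethylsilyl) ether of the target | C=C[C@@]1(C)C[C@H](OC(=O)C(=C)[C@@H](O[Si](C)(C)C)CO[Si](C)(C)C)[C@@H](C(=C)C(=O)O[Si](C)(C)C)[C@@H](O[Si](C)(C)C)[C@@H]1C(=C)CO[Si](C)(C)C | intermediate
30 | CNP0348657.7: (5S,6S,7S,8S,10R)-8-O-[(3R)-3,4-dihydroxy-2-methylidenebutanoyl]-6,15-dihydroxyelema-1,3,11(13)-trien-12-oic acid | C=C[C@@]1(C)C[C@H](OC(=O)C(=C)[C@@H](O)CO)[C@@H](C(=C)C(=O)O)[C@@H](O)[C@@H]1C(=C)CO | target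

**Count and risks**

Total steps: 15. Longest linear sequence: 13 (steps 1–10, 13–15); steps 11–12 make the side-chain acid.

Steps most likely to fail:

1. Step 1 (Proposed new method). Isoprene may add as the 4π partner across the pyrone, the endo-vinyl adduct may rearrange (Cope) to the fused isomer, facial selectivity may be low, or isoprene may polymerise. The fallback builds the quaternary centre by a thermal normal-demand Diels–Alder reaction of known type and resolves late. It uses neither 1 nor 2, sets out in their place from commercial 3,5-dibromo-2H-pyran-2-one F1 and methacrolein F2, and comes back to the route at compound 6. Heating F1 and F2 in toluene at 90 °C should give the racemic dibromo lactone aldehyde F3 with the formyl group endo, separated from its exo isomer. Zn in AcOH should remove the bridgehead bromine to give the racemic aldehyde F4. Ph3P=CH2 in THF at −78 → 0 °C should give racemic 6 F5, which is resolved by preparative chromatography on a chiral stationary phase.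

2. Step 9. The organocerium reagent may also attack the tert-butyl ester, the C8 alkoxide may lactonise onto C12, or the second addition and the Peterson elimination may stall. The fallback sets out from 14 and comes back at 16. Me(MeO)NH·HCl with AlMe3 in CH2Cl2 should open the lactone to the hydroxy Weinreb amide F6. Me3SiCH2MgCl in THF at 0 °C should add once to give the β-silyl ketone F7. Salt-free Ph3P=CH2 should convert F7 into allylsilane 16.

3. Step 15. The C6 hydroxyl may lactonise onto C12 during ester cleavage or work-up, or the side chain may be lost through attack of its own primary hydroxyl on the ester. The fallback sets out from 19, exchanges the tert-butyl ester for an allyl ester before the coupling, and comes back at 30 with a neutral last step. Me3SiOTf with 2,6-lutidine and buffered work-up should give the carboxylic acid F8. Allyl bromide with KHCO3 in DMF should give the allyl ester F9. Yamaguchi esterification with 24 should give the coupled allyl ester F10. mCPBA followed by AcOH/THF/H2O should give the tetraol allyl ester F11. Pd(PPh3)4 with morpholine in THF at rt should release 30 as its carboxylate.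

Further compounds
F1 | step 1 | 3,5-dibromo-2H-pyran-2-one | O=C1OC=C(Br)C=C1Br
F2 | step 1 | methacrolein | CC(=C)C=O
F3 | step 1 | racemic 4,6-dibromo-8-methyl-3-oxo-2-oxabicyclo[2.2.2]oct-5-ene-8-carbaldehyde (formyl endo) | O=C[C@@]1(C)C[C@@H]2OC(=O)[C@@]1(Br)C=C2Br.O=C[C@]1(C)C[C@H]2OC(=O)[C@]1(Br)C=C2Br
F4 | step 1 | racemic 6-bromo-8-methyl-3-oxo-2-oxabicyclo[2.2.2]oct-5-ene-8-carbaldehyde (formyl endo) | O=C[C@@]1(C)C[C@@H]2OC(=O)[C@H]1C=C2Br.O=C[C@]1(C)C[C@H]2OC(=O)[C@@H]1C=C2Br
F5 | step 1 | racemic 6 | C=C[C@@]1(C)C[C@@H]2OC(=O)[C@H]1C=C2Br.C=C[C@]1(C)C[C@H]2OC(=O)[C@@H]1C=C2Br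
F6 | step 9 | hydroxy Weinreb amide (as 16 but C5 bears C(=O)N(OMe)Me) | C=C[C@@]1(C)C[C@H](O)[C@@H](CC(=O)OC(C)(C)C)[C@@H](O[Si](CC)(CC)CC)[C@@H]1C(=O)N(C)OC
F7 | step 9 | β-silyl ketone (as 16 but C5 bears C(=O)CH2SiMe3) | C=C[C@@]1(C)C[C@H](O)[C@@H](CC(=O)OC(C)(C)C)[C@@H](O[Si](CC)(CC)CC)[C@@H]1C(=O)C[Si](C)(C)C
F8 | step 15 | carboxylic acid corresponding to 19 | C=C[C@@]1(C)C[C@H](O)[C@@H](C(=C)C(=O)O)[C@@H](O[Si](CC)(CC)CC)[C@@H]1C(=C)C[Si](C)(C)C
F9 | step 15 | allyl ester corresponding to 19 | C=C[C@@]1(C)C[C@H](O)[C@@H](C(=C)C(=O)OCC=C)[C@@H](O[Si](CC)(CC)CC)[C@@H]1C(=C)C[Si](C)(C)C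
F10 | step 15 | allyl ester corresponding to 26 | C=C[C@@]1(C)C[C@H](OC(=O)C(=C)[C@@H]2COC(C)(C)O2)[C@@H](C(=C)C(=O)OCC=C)[C@@H](O[Si](CC)(CC)CC)[C@@H]1C(=C)C[Si](C)(C)C
F11 | step 15 | allyl ester of the target acid (all four hydroxyls free) | C=C[C@@]1(C)C[C@H](OC(=O)C(=C)[C@@H](O)CO)[C@@H](C(=C)C(=O)OCC=C)[C@@H](O)[C@@H]1C(=C)CO
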